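The pitfall in a curve that rises and falls is to chase the isomer of the product A itself, so I followed what was left instead. You guessed that the percentages carry over to the new flask at 12 mM. At 0.625 d red and grey read 58% and 57% of that isomer, so I took your guess as my assumption.

| setting | red | grey | flask |
|---|---|---|---|
| starting material | 17 mM | 26 mM | 12 mM |
| remark | run made earlier | run made earlier |  |
| time |  |  | 15 d |

- red (time / d: isomer of the product A / %, target / %, starting material / %): 0.0833: 41, 3, 48; 0.208: 59, 2, 28; 0.625: 58, 6, 21; 1.25: 51, 5, 19; 4.00: 29, 5, 11; 10.0: 14, 5, 5
- grey (time / d: isomer of the product A / %, target / %, starting material / %): 0.0833: 41, 2, 48; 0.208: 58, 4, 27; 0.625: 57, 5, 21; 1.25: 48, 5, 20; 4.00: 30, 4, 10; 10.0: 9, 4, 4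

(readings scatter by 1.5 percentage points)

- what was read earlier has a scatter of 1.5 percentage points, one standard deviation

- the moment within 15 d at which there is most isomer of the product A
- the amount of isomer of the product A, in percent of the starting material charged, at that time

I called starting material plus isomer of the product A the pair, which stood at 78.5% on average at 0.625 d. From those readings I took 0.732 as the isomer's share of the pair, a pre-equilibrium value; red still read 0.725 at 4.00 d. Two fractions left did the rest, and I assumed the drain held back to the peak:

gap to that share left in red at 0.0833 d: 0.371, so closing rate = 11.9 d⁻¹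

pair drain, 0.625 d to 4.00 d, both runs: 0.200 d⁻¹

peak time = ln((closing + drain)/drain)/closing = 0.345 d

pair at the peak = 83.0%

peak height = share × pair × closing/(closing + drain) = 59.8%

The gap closed far faster than the pair drained, so my reckoned peak stood early in the time allowed.

The forecast, built on a “fast reversible isomerisation”, stood at 0.36 d and 60.5%, later and higher than my reckoning.

The flask gave 62.9% at 0.342 d, 3.1 percentage points above my height, its pair standing at 87.1% against my 83.0%. The steps behind it were these:

    isomer of the product A ⇌ starting material (k = 0.00220 min⁻¹)
    2 starting material → homo dimer (k = 0.0220 M⁻¹ min⁻¹)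
    target ⇌ isomer of the product B (K = 25.0, k = 0.00140 min⁻¹)
    target ⇌ isomer of the product A (K = 1.10, k = 3.30 × 10⁻⁵ min⁻¹)
    starting material ⇌ target (K = 2.40, k = 3.50 × 10⁻⁴ min⁻¹)

At 15.0 d the flask held 2.91% of starting material, which the share turned into 7.95% of the isomer of the product A, and it held 7.87%. The neighbour charged with 30 mM held 2.17% of starting material at 15.0 d, which the share turned into 5.93%, and it held 5.85% of that isomer.

The numbers in the tables stem from a simulated flask with made-up constants; the scatter is artificial.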